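**Retrosynthetic overview**

1. Locants used below: ring A = C1(=O)–C2–C3–C4(Me2)–C5–C10 with the ether bridge C3–O–C6H2–C5; ring B = δ-lactone C10–C20H2–O–C7(=O)–C8(OH)–C9; ring C = cyclohexane C8–C9–C11–C12–C13–C14; side chain C16(=C17H2)–C15HO on C13.
2. Key disconnection: the C11–C12 bond of ring C, closed by 6-endo-trig cyclisation of a primary C11 radical (C9–CH2–SePh) onto a 2-acetylallyl group on C8. The enabling feature: C12 is β to the C16 carbonyl through C13 (terminus of an α-substituted enone while the side chain is an acetyl) and lies 1,6 to C11 across C9–C8–C14–C13, the two arms (C14 on C8, C11 on C9) being trans on ring B.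
3. The acrolein unit is then drawn from the C13 acetyl (Wittig methylenation, allylic oxidation). The 2-acetylallyl group and 8-OH come from a Barbier addition to the C8 ketone of a spiro α-keto-δ-lactone; C11 comes from Mannich methylenation and selenol addition at C9.
4. The keto lactone comes from 4,4-dimethylcyclohexa-2,5-dienone: asymmetric vinyl addition (C5), C10 alkylation with ethyl 2-(bromomethyl)acrylate (C9–C8–C7), C10 hydroxymethylation with lactonisation (C20, ring B), oxa-Michael closure of the ether bridge, ozonolysis to the C8 ketone.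
5. Ring order: carbocycle of ring A (purchased) → lactone ring B → ether bridge of ring A → ring C (key step).

Key step: step 13

Remark on the chemistry: keto lactones 13–16 are enolisable at C9; 14 and 16 are drawn as enols, and C9 becomes configurationally fixed only in step 12.

**Route**

Step 1
Reactants: 1 4,4-dimethylcyclohex-2-en-1-one
Product: 2 4,4-dimethylcyclohexa-2,5-dien-1-one
Conditions: DDQ (1.2 equiv), 1,4-dioxane, reflux
Reagents that add atoms: none
Why: DDQ dehydrogenation of an enone whose γ-carbon is quaternary can only introduce the second α,β-double bond, so the cross-conjugated dienone should form without aromatisation.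

Step 2
Reactants: 2 4,4-dimethylcyclohexa-2,5-dien-1-one
Product: 3 (5S)-5-ethenyl-4,4-dimethylcyclohex-2-en-1-one
Conditions: CH2=CHBF3K (0.9 equiv), [Rh(cod)2]BF4 (3 mol %), (S)-BINAP (3.3 mol %), toluene–H2O 10:1, 100 °C
Reagents that add atoms: potassium vinyltrifluoroborate (C=C[B-](F)(F)F.[K+])
Why: Rhodium/BINAP-catalysed asymmetric 1,4-addition of an alkenylboron reagent (Hayashi–Miyaura reaction) desymmetrises the prochiral dienone, the ligand choosing one of the two enantiotopic faces of either β-carbon and so setting C5; (S)-BINAP is the enantiomer expected by analogy with 2-cyclohexenone to give 5S.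

Step 3
Reactants: 3 (5S)-5-ethenyl-4,4-dimethylcyclohex-2-en-1-one
Product: 4 (1R)-2,2-dimethyl-5-oxocyclohex-3-ene-1-carbaldehyde
Conditions: O3, CH2Cl2–MeOH 4:1, −78 °C (Sudan Red 7B end point); then Me2S, −78 °C → rt
Reagents that add atoms: ozone ([O-][O+]=O)
Why: Ozonolysis to a dye end point should cleave the electron-rich vinyl group well before the electron-poor enone double bond, and the neutral reductive work-up leaves the C5 centre α to the new aldehyde untouched.

Step 4
Reactants: 4 (1R)-2,2-dimethyl-5-oxocyclohex-3-ene-1-carbaldehyde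
Product: 6 (5R)-5-{[(tert-butyldimethylsilyl)oxy]methyl}-4,4-dimethylcyclohex-2-en-1-one, via primary alcohol 5 (not isolated)
Conditions: NaBH(OAc)3, CH2Cl2, rt; then imidazole, TBSCl, rt
Reagents that add atoms: tert-butyldimethylsilyl chloride (CC(C)(C)[Si](C)(C)Cl)
Why: Triacetoxyborohydride reduction is selective for the aldehyde over the enone, and immediate silylation keeps the hydroxymethyl group from adding to the enone before C10 has been built.

Step 5
Reactants: 6 (5R)-5-{[(tert-butyldimethylsilyl)oxy]methyl}-4,4-dimethylcyclohex-2-en-1-one; 7 ethyl 2-(bromomethyl)prop-2-enoate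
Product: 8 ethyl 2-{[(1R,6R)-6-{[(tert-butyldimethylsilyl)oxy]methyl}-5,5-dimethyl-2-oxocyclohex-3-en-1-yl]methyl}prop-2-enoate
Conditions: LDA, THF, −78 °C; then 7, −78 → −20 °C
Reagents that add atoms: none
Why: Kinetic α′-deprotonation of the enone (its only enolisable position) and alkylation of the lithium enolate with the reactive allylic bromide should occur anti to the C5 substituent; the C10 configuration is of no consequence because C10 is enolised again in step 6.

Step 6
Reactants: 8 ethyl 2-{[(1R,6R)-6-{[(tert-butyldimethylsilyl)oxy]methyl}-5,5-dimethyl-2-oxocyclohex-3-en-1-yl]methyl}prop-2-enoate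
Product: 10 (6S,11S)-11-{[(tert-butyldimethylsilyl)oxy]methyl}-10,10-dimethyl-4-methylidene-2-oxaspiro[5.5]undec-8-ene-3,7-dione, via aldol alkoxide 9 (not isolated)
Conditions: LDA, THF, −78 °C; then CH2O (gas from cracked paraformaldehyde), −78 → 0 °C; then rt; then H2O
Reagents that add atoms: formaldehyde (C=O)
Why: Aldol addition of the tetrasubstituted enolate to formaldehyde anti to the neighbouring C5 substituent should make C10 quaternary (C20 trans and C9 cis to the silyloxymethyl group), and the alkoxide then closes ring B on the acrylate ester (lactonisation), which also blocks retro-aldol loss of formaldehyde.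

Step 7
Reactants: 10 (6S,11S)-11-{[(tert-butyldimethylsilyl)oxy]methyl}-10,10-dimethyl-4-methylidene-2-oxaspiro[5.5]undec-8-ene-3,7-dione
Product: 12 8,8-dimethyl-5'-methylidenespiro[6-oxabicyclo[3.2.1]octane-2,3'-oxane]-3,6'-dione (ether bridge syn to the lactone C9H2), via primary alcohol 11 (not isolated)
Conditions: HF·pyridine, THF, 0 °C → rt; then DBU (0.2 equiv), CH2Cl2, rt
Reagents that add atoms: none
Why: Desilylation followed by base-catalysed intramolecular oxa-Michael addition (5-exo-trig) of the C6 hydroxyl to the ring A enone closes the ether bridge; the one-carbon tether can reach C3 only from its own face, so C3 is set cis to C6.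

Step 8
Reactants: 12 8,8-dimethyl-5'-methylidenespiro[6-oxabicyclo[3.2.1]octane-2,3'-oxane]-3,6'-dione
Product: 13 8,8-dimethylspiro[6-oxabicyclo[3.2.1]octane-2,3'-oxane]-3,5',6'-trione
Conditions: O3, CH2Cl2, −78 °C; then Me2S, −78 °C → rt
Reagents that add atoms: ozone ([O-][O+]=O)
Why: With the ring A alkene consumed in step 7, ozonolysis can cleave only the exocyclic methylene of the lactone, which unveils the C8 ketone of an α-keto lactone.

Step 9
Reactants: 13 8,8-dimethylspiro[6-oxabicyclo[3.2.1]octane-2,3'-oxane]-3,5',6'-trione
Product: 16 5'-hydroxy-8,8-dimethyl-4'-[(phenylselanyl)methyl]spiro[6-oxabicyclo[3.2.1]octane-2,3'-oxan]-4'-ene-3,6'-dione (enol form), via Mannich base 14 (not isolated), via exo-methylene ketolactone 15 (not isolated)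
Conditions: CH2=NMe2+ I− (Eschenmoser's salt), CH2Cl2, rt; then PhSeH, 40 °C
Reagents that add atoms: N,N-dimethylmethyleneiminium iodide (C=[N+](C)C.[I-]); benzeneselenol ([SeH]c1ccccc1)
Why: Mannich reaction at C9 (the only enolised α-carbon), elimination of dimethylamine to the exo-methylene keto lactone and conjugate addition of the selenol should install C11 as a CH2SePh group, a stable latent primary radical.

Step 10
Reactants: 17 but-3-en-2-one
Product: 18 3-(hydroxymethyl)but-3-en-2-one
Conditions: aq CH2O (37 %), DABCO (0.1 equiv), THF, rt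
Reagents that add atoms: formaldehyde (C=O)
Why: Morita–Baylis–Hillman reaction of methyl vinyl ketone with formaldehyde gives the α-(hydroxymethyl) enone.

Step 11
Reactants: 18 3-(hydroxymethyl)but-3-en-2-one
Product: 19 3-(bromomethyl)but-3-en-2-one
Conditions: PBr3 (0.4 equiv), Et2O, −10 → 0 °C; used promptly
Reagents that add atoms: phosphorus tribromide (BrP(Br)Br)
Why: Bromination of the primary allylic alcohol with PBr3 should be clean because direct and allylic substitution give the same bromide.

Step 12
Reactants: 16 5'-hydroxy-8,8-dimethyl-4'-[(phenylselanyl)methyl]spiro[6-oxabicyclo[3.2.1]octane-2,3'-oxan]-4'-ene-3,6'-dione; 19 3-(bromomethyl)but-3-en-2-one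
Product: 20 5'-hydroxy-8,8-dimethyl-5'-(2-methylidene-3-oxobutyl)-4'-[(phenylselanyl)methyl]spiro[6-oxabicyclo[3.2.1]octane-2,3'-oxane]-3,6'-dione (8-OH cis to the CH2SePh group)
Conditions: indium powder, THF–H2O 1:1, rt
Reagents that add atoms: none
Why: Indium-mediated Barbier allylation in water should add the 2-acetylallyl unit to the keto tautomer at C8, the most electrophilic carbonyl, anti to the C9 substituent and away from the ring A carbonyl carbon C1 that sits axial on the lactone; C9 equilibrates through the enol beforehand and is expected to react as the epimer that keeps CH2SePh anti to the bulky C5 (dynamic resolution).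

Step 13
Reactants: 20 5'-hydroxy-8,8-dimethyl-5'-(2-methylidene-3-oxobutyl)-4'-[(phenylselanyl)methyl]spiro[6-oxabicyclo[3.2.1]octane-2,3'-oxane]-3,6'-dione
Product: 21 13-acetyl tetracycle (the target with acetyl in place of the acrolein unit; acetyl equatorial and trans to 8-OH)
Conditions: Bu3SnH (1.3 equiv, syringe pump), AIBN (0.2 equiv), benzene (0.005 M), 80 °C; then DBU (0.3 equiv), CH2Cl2, rt
Reagents that add atoms: none
Why: Bu3Sn• abstracts the phenylselanyl group to give the primary C11 radical, which adds to the unsubstituted terminus C12 of the α-substituted enone; the tertiary α-keto radical at C13 then takes hydrogen from Bu3SnH. The closest known reaction type is the tin hydride cyclisation of hex-5-enyl radicals carrying an acyl group on the internal alkene carbon, which closes six-membered rings onto α-methylene carbonyl acceptors. Ring C closes in the 6-endo-trig mode because the alternative 5-exo attack would hit the fully substituted, electron-poor α-carbon C13. C8 and C9 are already fixed with their arms trans on ring B, so a chair-like transition state should give the trans-fused lactone–cyclohexane directly. The new centre C13 is not relied on kinetically: it is α to the acetyl group and DBU equilibrates it to the equatorial epimer (trans to 8-OH), the only one without a 1,3-diaxial contact with the axial 8-OH. The selectivity needed is cyclisation over premature reduction of the radical, secured by high dilution with slow stannane addition and by the polarity match between the nucleophilic alkyl radical and the enone.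

Step 14
Reactants: 21 13-acetyl tetracycle
Product: 22 13-isopropenyl tetracycle (prop-1-en-2-yl at C13)
Conditions: Ph3PCH3Br, KOtBu, THF, 0 °C; then 21, 0 °C → rt
Reagents that add atoms: methyltriphenylphosphonium bromide (C[P+](c1ccccc1)(c1ccccc1)c1ccccc1.[Br-])
Why: Wittig methylenation should take the unhindered methyl ketone in preference to the C1 ketone, which is flanked by the quaternary spiro carbon, and leave the lactone untouched; any base-induced epimerisation at C13 returns to the equatorial isomer.

Step 15
Reactants: 22 13-isopropenyl tetracycle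
Product: 24 CNP0525385.1, via allylic alcohol 23 (not isolated)
Conditions: SeO2 (0.3 equiv), t-BuOOH (3 equiv), CH2Cl2, rt; then PhI(OAc)2, TEMPO (0.1 equiv), CH2Cl2, rt
Reagents that add atoms: tert-butyl hydroperoxide (CC(C)(C)OO)
Why: SeO2/t-BuOOH allylic oxidation (ene reaction, then [2,3]-shift) of the 1,1-disubstituted alkene should attack the methyl group rather than the hindered ring methine, and TEMPO/PhI(OAc)2 then oxidises only the primary allylic alcohol, not the tertiary 8-OH, to the enal.

**Compound list**

1 | 4,4-dimethylcyclohex-2-en-1-one | CC1(C)CCC(=O)C=C1 | starting material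
2 | 4,4-dimethylcyclohexa-2,5-dien-1-one | CC1(C)C=CC(=O)C=C1 | intermediate
3 | (5S)-5-ethenyl-4,4-dimethylcyclohex-2-en-1-one | O=C1C=CC(C)(C)[C@H](C=C)C1 | intermediate
4 | (1R)-2,2-dimethyl-5-oxocyclohex-3-ene-1-carbaldehyde | O=C1C=CC(C)(C)[C@H](C=O)C1 | intermediate
5 | (5R)-5-(hydroxymethyl)-4,4-dimethylcyclohex-2-en-1-one | O=C1C=CC(C)(C)[C@H](CO)C1 | intermediate
6 | (5R)-5-{[(tert-butyldimethylsilyl)oxy]methyl}-4,4-dimethylcyclohex-2-en-1-one | O=C1C=CC(C)(C)[C@H](CO[Si](C)(C)C(C)(C)C)C1 | intermediate
7 | ethyl 2-(bromomethyl)prop-2-enoate | C=C(CBr)C(=O)OCC | starting material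
8 | ethyl 2-{[(1R,6R)-6-{[(tert-butyldimethylsilyl)oxy]methyl}-5,5-dimethyl-2-oxocyclohex-3-en-1-yl]methyl}prop-2-enoate (trans) | CCOC(=O)C(=C)C[C@H]1C(=O)C=CC(C)(C)[C@@H]1CO[Si](C)(C)C(C)(C)C | intermediate
9 | ethyl 2-{[(1S,6S)-6-{[(tert-butyldimethylsilyl)oxy]methyl}-1-(hydroxymethyl)-5,5-dimethyl-2-oxocyclohex-3-en-1-yl]methyl}prop-2-enoate (formed as its lithium alkoxide; CH2OH trans to CH2OTBS) | CCOC(=O)C(=C)C[C@]1(CO)C(=O)C=CC(C)(C)[C@@H]1CO[Si](C)(C)C(C)(C)C | intermediate
10 | (6S,11S)-11-{[(tert-butyldimethylsilyl)oxy]methyl}-10,10-dimethyl-4-methylidene-2-oxaspiro[5.5]undec-8-ene-3,7-dione | C=C1C[C@]2(COC1=O)C(=O)C=CC(C)(C)[C@@H]2CO[Si](C)(C)C(C)(C)C | intermediate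
11 | (6S,11S)-11-(hydroxymethyl)-10,10-dimethyl-4-methylidene-2-oxaspiro[5.5]undec-8-ene-3,7-dione | C=C1C[C@]2(COC1=O)C(=O)C=CC(C)(C)[C@@H]2CO | intermediate
12 | 8,8-dimethyl-5'-methylidenespiro[6-oxabicyclo[3.2.1]octane-2,3'-oxane]-3,6'-dione (3S,5S,10S in target locants; lactone CH2O anti, C9H2 syn to the ether bridge) | C=C1C[C@]3(COC1=O)C(=O)C[C@@H]2OC[C@H]3C2(C)C | intermediate
13 | 8,8-dimethylspiro[6-oxabicyclo[3.2.1]octane-2,3'-oxane]-3,5',6'-trione (C8 keto lactone, keto form shown) | O=C1C[C@]3(COC1=O)C(=O)C[C@@H]2OC[C@H]3C2(C)C | intermediate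
14 | Mannich base: C9-[(dimethylamino)methyl] derivative of 13 (enol form shown) | OC1=C(CN(C)C)[C@]3(COC1=O)C(=O)C[C@@H]2OC[C@H]3C2(C)C | intermediate
15 | 8,8-dimethyl-4'-methylidenespiro[6-oxabicyclo[3.2.1]octane-2,3'-oxane]-3,5',6'-trione (C9 exo-methylene keto lactone) | O=C1C(=C)[C@]3(COC1=O)C(=O)C[C@@H]2OC[C@H]3C2(C)C | intermediate
16 | 5'-hydroxy-8,8-dimethyl-4'-[(phenylselanyl)methyl]spiro[6-oxabicyclo[3.2.1]octane-2,3'-oxan]-4'-ene-3,6'-dione (enol of the C9-CH2SePh keto lactone) | OC1=C(C[Se]c2ccccc2)[C@]3(COC1=O)C(=O)C[C@@H]2OC[C@H]3C2(C)C | intermediate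
17 | but-3-en-2-one | CC(=O)C=C | starting material
18 | 3-(hydroxymethyl)but-3-en-2-one | CC(=O)C(=C)CO | intermediate
19 | 3-(bromomethyl)but-3-en-2-one | CC(=O)C(=C)CBr | intermediate
20 | 5'-hydroxy-8,8-dimethyl-5'-(2-methylidene-3-oxobutyl)-4'-[(phenylselanyl)methyl]spiro[6-oxabicyclo[3.2.1]octane-2,3'-oxane]-3,6'-dione (3S,5S,8S,9S,10R in target locants; 8-OH cis to CH2SePh and syn to the ring A carbonyl) | CC(=O)C(=C)C[C@]1(O)[C@@H](C[Se]c2ccccc2)[C@]3(COC1=O)C(=O)C[C@@H]2OC[C@H]3C2(C)C | intermediate
21 | 13-acetyl tetracycle: the target with COCH3 at C13 in place of the acrolein unit (13R, acetyl equatorial, trans to 8-OH) | CC(=O)[C@@H]1CC[C@H]2[C@]3(COC(=O)[C@]2(O)C1)C(=O)C[C@@H]1OC[C@H]3C1(C)C | intermediate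
22 | 13-isopropenyl tetracycle: the target with C(CH3)=CH2 at C13 | C=C(C)[C@@H]1CC[C@H]2[C@]3(COC(=O)[C@]2(O)C1)C(=O)C[C@@H]1OC[C@H]3C1(C)C | intermediate
23 | allylic alcohol: the target with C(=CH2)CH2OH at C13 | C=C(CO)[C@@H]1CC[C@H]2[C@]3(COC(=O)[C@]2(O)C1)C(=O)C[C@@H]1OC[C@H]3C1(C)C | intermediate
24 | CNP0525385.1 | C=C(C=O)[C@@H]1CC[C@H]2[C@]3(COC(=O)[C@]2(O)C1)C(=O)C[C@@H]1OC[C@H]3C1(C)C | target

**Step count and risks**

Total step count: 15. Longest linear sequence: 13 steps (steps 1–9 and 12–15; steps 10–11 make reagent 19).

The three steps most likely to fail: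

Step 12. The risk is incomplete stereocontrol: the allyl reagent may add to the wrong C9 epimer of the enolisable keto lactone or to the wrong face of C8, and the selenide may be lost by retro-Michael reaction. The fallback sets C8 before C9. It sets out from 13, which is taken through the first stage of step 9 only (Eschenmoser's salt, then mild base) to the exo-methylene keto lactone 15; this has no C9 stereocentre. Indium and 19 in THF–H2O should then add to C8 under control of the spiro centre alone and give the bis-methylene tertiary alcohol F1. Radical-chain addition of excess PhSeH (AIBN, benzene, 60 °C) should place PhSe on C11 and hydrogen on C9 from the open face of the tertiary radical, while PhSeH also adds conjugatively to the enone, giving the bis-selenide F2. DBU in CH2Cl2 then removes only the selenide β to the ketone by retro-Michael reaction, and the route is rejoined at 20.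

Step 13. The risk is that the primary radical is reduced by the stannane, or shifts a hydrogen atom, before it closes the ring, which becomes likely if the enone is tied up as a cyclic hemiketal with 8-OH. The fallback closes the same bond without any hydrogen-atom donor. It sets out from 20: MeI and NaI in DMF at 60 °C should exchange the selenide (through the methylselenonium salt) for iodide and give the primary iodide F3. Zinc dust with catalytic NiCl2·6H2O in pyridine at 60 °C (nickel-catalysed reductive conjugate addition of an alkyl halide to an enone), followed by the DBU equilibration, should then give 21, where the route is rejoined.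

Step 2. The risk is poor enantiotopic-face selection on the hindered dienone, or a second vinyl addition to the product enone. The fallback replaces the metal-catalysed step by an organocatalytic desymmetrisation. It sets out from 2: nitromethane with a cinchona-derived primary amine (9-amino-9-deoxy-epi-quinine or -epi-quinidine series, with benzoic acid; the pseudo-enantiomer is chosen that gives the R adduct) should add by iminium activation to give the nitromethyl enone F4. A Nef reaction (NaOMe in MeOH, then buffered aqueous TiCl3 with NH4OAc) should convert the nitromethyl group into the aldehyde, and the route is rejoined at 4.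

Further compounds
F1 | step 12 | 5'-hydroxy-8,8-dimethyl-4'-methylidene-5'-(2-methylidene-3-oxobutyl)spiro[6-oxabicyclo[3.2.1]octane-2,3'-oxane]-3,6'-dione (bis-methylene tertiary alcohol) | CC(=O)C(=C)C[C@]1(O)C(=C)[C@]3(COC1=O)C(=O)C[C@@H]2OC[C@H]3C2(C)C
F2 | step 12 | bis-selenide: 20 carrying a second phenylselanyl group on C12 (C13 a mixture of epimers) | CC(=O)C(C[Se]c1ccccc1)C[C@]1(O)[C@@H](C[Se]c2ccccc2)[C@]3(COC1=O)C(=O)C[C@@H]2OC[C@H]3C2(C)C
F3 | step 13 | primary iodide: 20 with iodine in place of the phenylselanyl group | CC(=O)C(=C)C[C@]1(O)[C@@H](CI)[C@]3(COC1=O)C(=O)C[C@@H]2OC[C@H]3C2(C)C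
F4 | step 2 | (5R)-4,4-dimethyl-5-(nitromethyl)cyclohex-2-en-1-one | O=C1C=CC(C)(C)[C@H](C[N+](=O)[O-])C1
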